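The trimethylcyclohexene (ring A) is disconnected across its tetrasubstituted C1=C2 alkene. The bonds C2–C3 (methyl-bearing carbon to the allylic ring CH2) and C1–C6 (chain-bearing carbon to the gem-dimethyl carbon) are formed together in a Lewis-acid-promoted Diels–Alder reaction of methyl but-2-ynoate with 4-methylpenta-1,3-diene. The alkyne delivers C1=C2 with its methyl group and a one-carbon handle for the side chain; the diene delivers C3–C6, and its quaternary carbon prevents aromatisation. The adduct becomes β-cyclogeranyl bromide, then an (E)-diene by propargylation and carboalumination–vinylation, which is joined by B-alkyl Suzuki coupling to a bromodihydropyranone–butyrolactone made by two catalyst-controlled additions.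

Key step: step 1

Assumption: the facial sense of the two catalyst-controlled steps (7 and 9) is assigned by analogy with the accepted models for these catalyst classes; if either shows the opposite sense, its mirror-image form is used. Compounds 1, 2, 7, 10, 13, 14 and 18 are taken as catalogue materials.

Step 1
Reactants: 1 4-methylpenta-1,3-diene; 2 methyl but-2-ynoate
Product: 3 methyl 2,6,6-trimethylcyclohexa-1,4-diene-1-carboxylate
Conditions: EtAlCl2 (30 mol %), CH2Cl2, −20 °C to rt, slow addition of 1 (3 equiv)
Reagents that add atoms: none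
Why: Coordination of EtAlCl2 to the ester lowers the LUMO of the ynoate, and a strongly asynchronous [4+2] cycloaddition (Diels–Alder reaction) should follow in which the unsubstituted CH2 terminus of the diene, which has the largest HOMO coefficient, bonds to the methyl-bearing β-carbon while the gem-dimethyl terminus, with tertiary allyl cation character, closes onto the ester-bearing α-carbon. The closest known reaction type is the aluminium-halide-promoted Diels–Alder reaction of propiolates and tetrolates with 1,3-dienes. The cyclohexa-1,4-diene ring is closed as a six-membered ring by suprafacial addition across the s-cis diene; in the stepwise limit this is collapse of an allyl cation–aluminium allenoate ion pair at its tertiary end, a six-ring closure preferred over the four-ring alternative. No stereocentre is formed. The step needs "ortho" regioselectivity, which the matched polarisation of the diene (two donor methyls on one terminus) and the ynoate (acceptor on one carbon) should secure, and chemoselectivity over cationic oligomerisation of the diene, which the proton-scavenging alkylaluminium chloride, the low temperature and the slow addition should secure. The quaternary carbon blocks aromatisation of the adduct.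

Step 2
Reactants: 3 methyl 2,6,6-trimethylcyclohexa-1,4-diene-1-carboxylate
Product: 4 methyl 2,6,6-trimethylcyclohex-1-ene-1-carboxylate
Conditions: H2 (1 atm), RhCl(PPh3)3 (5 mol %), toluene/EtOH, rt
Reagents that add atoms: none
Why: Chemoselective homogeneous hydrogenation: RhCl(PPh3)3 should reduce the cis-disubstituted C4=C5 alkene far faster than the tetrasubstituted, ester-conjugated C1=C2 alkene and should not move double bonds into conjugation.

Step 3
Reactants: 4 methyl 2,6,6-trimethylcyclohex-1-ene-1-carboxylate
Product: 5 (2,6,6-trimethylcyclohex-1-en-1-yl)methanol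
Conditions: LiAlH4, Et2O, 0 °C to rt
Reagents that add atoms: none
Why: LiAlH4 reduction of the hindered conjugated ester should give the primary allylic alcohol by 1,2-addition only, the twisted tetrasubstituted alkene being inert to hydride.

Step 4
Reactants: 5 (2,6,6-trimethylcyclohex-1-en-1-yl)methanol
Product: 6 2-(bromomethyl)-1,3,3-trimethylcyclohex-1-ene
Conditions: PBr3, pyridine (cat.), Et2O, −10 °C; used crude
Reagents that add atoms: phosphorus tribromide, BrP(Br)Br
Why: Bromide displaces the phosphite ester of the primary allylic alcohol (SN2); the SN2′ mode would have to attack a fully substituted carbon and is not expected.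

Step 5
Reactants: 6 2-(bromomethyl)-1,3,3-trimethylcyclohex-1-ene; 7 1-(trimethylsilyl)prop-1-yne
Product: 9 2-(but-3-yn-1-yl)-1,3,3-trimethylcyclohex-1-ene, via silylalkyne 8 (not isolated)
Conditions: 7, n-BuLi, THF, −78 to −20 °C; 6, −78 °C to rt; then K2CO3 (cat.), MeOH, rt
Reagents that add atoms: none
Why: Propargylation then protodesilylation: 3-lithio-1-(trimethylsilyl)propyne alkylates primary allylic bromides at its propargylic carbon (the silyl group suppresses allenyl coupling), and methanolic carbonate then cleaves the alkynyl–silicon bond.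

Step 6
Reactants: 9 2-(but-3-yn-1-yl)-1,3,3-trimethylcyclohex-1-ene; 10 bromoethene
Product: 12 1,3,3-trimethyl-2-[(3E)-3-methylhexa-3,5-dien-1-yl]cyclohex-1-ene, via alkenylalane 11 (not isolated)
Conditions: Me3Al, Cp2ZrCl2 (25 mol %), CH2Cl2, 0 °C to rt; then 10, Pd(PPh3)4 (5 mol %), ZnCl2 (20 mol %), THF, rt
Reagents that add atoms: trimethylaluminium, C[Al](C)C
Why: Zirconium-catalysed syn-carboalumination of the terminal alkyne puts methyl on the internal and aluminium on the terminal carbon, which fixes the E trisubstituted alkene, and the alkenylalane couples with bromoethene with retention (Negishi carboalumination and Negishi coupling).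

Step 7
Reactants: 13 furan-2(5H)-one; 14 potassium trifluoro(vinyl)borate
Product: 15 (4S)-4-ethenyloxolan-2-one
Conditions: [Rh(cod)2]BF4 (3 mol %), (S)-BINAP (3.3 mol %), toluene/H2O, 100 °C
Reagents that add atoms: none
Why: Rhodium/BINAP-catalysed asymmetric 1,4-addition of an alkenylboron reagent to an unsaturated lactone (Hayashi–Miyaura reaction); the (S)-BINAP complex should deliver the vinyl group to the same enone face as with cyclic enones, which sets the β-stereocentre as S.

Step 8
Reactants: 15 (4S)-4-ethenyloxolan-2-one
Product: 17 (3R)-5-oxooxolane-3-carbaldehyde, via ozonide 16 (not isolated)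
Conditions: O3, CH2Cl2, −78 °C; then PPh3, −78 °C to rt; used crude
Reagents that add atoms: ozone, [O-][O+]=O
Why: Ozonolysis with reductive work-up cleaves the vinyl group under base-free conditions, so the α-stereocentre and the β-acyloxy aldehyde should survive (the descriptor changes from S to R only through the priority change).

Step 9
Reactants: 17 (3R)-5-oxooxolane-3-carbaldehyde; 18 (E)-1-methoxybuta-1,3-diene
Product: 19 (4R)-4-[(2R,6S)-6-methoxy-3,6-dihydro-2H-pyran-2-yl]oxolan-2-one
Conditions: CrCl(L) (5 mol %; L = dianion of the Schiff base of 3-(1-adamantyl)-2-hydroxy-5-methylbenzaldehyde and one enantiomer of cis-1-aminoindan-2-ol), 4 Å molecular sieves, acetone, rt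
Reagents that add atoms: none
Why: Chiral Lewis-acid-catalysed hetero-Diels–Alder reaction of an aldehyde with a 1-alkoxydiene: the trivalent chromium complex, in the enantiomer that exposes the Re face of the formyl group, should set the new carbinol carbon as R under catalyst control, and endo addition gives the cis acetal whose anomeric centre is erased in step 10.

Step 10
Reactants: 19 (4R)-4-[(2R,6S)-6-methoxy-3,6-dihydro-2H-pyran-2-yl]oxolan-2-one
Product: 21 (6R)-6-[(3R)-5-oxooxolan-3-yl]-5,6-dihydro-2H-pyran-2-one, via lactol 20 (not isolated)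
Conditions: CrO3, H2SO4, acetone/H2O, 0 °C
Reagents that add atoms: water, O
Why: Aqueous acid hydrolyses the allylic mixed acetal to the lactol and chromic acid oxidises it at once to the α,β-unsaturated δ-lactone (Jones oxidation), leaving both stereocentres and the butyrolactone untouched.

Step 11
Reactants: 21 (6R)-6-[(3R)-5-oxooxolan-3-yl]-5,6-dihydro-2H-pyran-2-one
Product: 23 (6R)-3-bromo-6-[(3R)-5-oxooxolan-3-yl]-5,6-dihydro-2H-pyran-2-one, via dibromide 22 (not isolated)
Conditions: Br2, CH2Cl2, 0 °C; then Et3N, 0 °C to rt
Reagents that add atoms: bromine, BrBr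
Why: Bromine addition to the enoate followed by amine-induced loss of HBr (acidic α-hydrogen, β-bromide leaving) should give the α-bromo enoate (addition–dehydrobromination).

Step 12
Reactants: 12 1,3,3-trimethyl-2-[(3E)-3-methylhexa-3,5-dien-1-yl]cyclohex-1-ene; 23 (6R)-3-bromo-6-[(3R)-5-oxooxolan-3-yl]-5,6-dihydro-2H-pyran-2-one
Product: 25 (6R)-3-[(3E)-4-methyl-6-(2,6,6-trimethylcyclohex-1-en-1-yl)hex-3-en-1-yl]-6-[(3R)-5-oxooxolan-3-yl]-5,6-dihydro-2H-pyran-2-one (target), via alkylborane 24 (not isolated)
Conditions: 12, 9-BBN-H, THF, 0 °C to rt; then 23, Pd(dppf)Cl2 (5 mol %), AsPh3 (10 mol %), K3PO4 (3 M aq), DMF, rt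
Reagents that add atoms: none
Why: 9-BBN should hydroborate only the monosubstituted terminus of the diene (anti-Markovnikov), and the primary alkylborane couples with the α-bromo enoate under palladium catalysis (B-alkyl Suzuki–Miyaura coupling) with phosphate base at room temperature, conditions chosen to spare both lactones and both stereocentres.

Compound list
1 | 4-methylpenta-1,3-diene | CC(C)=CC=C | starting material
2 | methyl but-2-ynoate | CC#CC(=O)OC | starting material
3 | methyl 2,6,6-trimethylcyclohexa-1,4-diene-1-carboxylate | COC(=O)C1=C(C)CC=CC1(C)C | intermediate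
4 | methyl 2,6,6-trimethylcyclohex-1-ene-1-carboxylate | COC(=O)C1=C(C)CCCC1(C)C | intermediate
5 | (2,6,6-trimethylcyclohex-1-en-1-yl)methanol | OCC1=C(C)CCCC1(C)C | intermediate
6 | 2-(bromomethyl)-1,3,3-trimethylcyclohex-1-ene | BrCC1=C(C)CCCC1(C)C | intermediate
7 | 1-(trimethylsilyl)prop-1-yne | CC#C[Si](C)(C)C | starting material
8 | trimethyl[4-(2,6,6-trimethylcyclohex-1-en-1-yl)but-1-yn-1-yl]silane | C[Si](C)(C)C#CCCC1=C(C)CCCC1(C)C | intermediate
9 | 2-(but-3-yn-1-yl)-1,3,3-trimethylcyclohex-1-ene | C#CCCC1=C(C)CCCC1(C)C | intermediate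
10 | bromoethene | C=CBr | starting material
11 | dimethyl[(1E)-2-methyl-4-(2,6,6-trimethylcyclohex-1-en-1-yl)but-1-en-1-yl]alumane | C[Al](C)/C=C(C)/CCC1=C(C)CCCC1(C)C | intermediate
12 | 1,3,3-trimethyl-2-[(3E)-3-methylhexa-3,5-dien-1-yl]cyclohex-1-ene | C=C/C=C(C)/CCC1=C(C)CCCC1(C)C | intermediate
13 | furan-2(5H)-one | O=C1OCC=C1 | starting material
14 | potassium trifluoro(vinyl)borate | [K+].C=C[B-](F)(F)F | starting material
15 | (4S)-4-ethenyloxolan-2-one | C=C[C@H]1COC(=O)C1 | intermediate
16 | (4R)-4-(1,2,4-trioxolan-3-yl)oxolan-2-one (epimers at the trioxolane carbon) | O1COOC1[C@H]1COC(=O)C1 | intermediate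
17 | (3R)-5-oxooxolane-3-carbaldehyde | O=C[C@H]1COC(=O)C1 | intermediate
18 | (E)-1-methoxybuta-1,3-diene | CO/C=C/C=C | starting material
19 | (4R)-4-[(2R,6S)-6-methoxy-3,6-dihydro-2H-pyran-2-yl]oxolan-2-one | CO[C@@H]1C=CC[C@H]([C@H]2COC(=O)C2)O1 | intermediate
20 | (4R)-4-[(2R)-6-hydroxy-3,6-dihydro-2H-pyran-2-yl]oxolan-2-one (anomers) | OC1C=CC[C@H]([C@H]2COC(=O)C2)O1 | intermediate
21 | (6R)-6-[(3R)-5-oxooxolan-3-yl]-5,6-dihydro-2H-pyran-2-one | O=C1C=CC[C@H]([C@H]2COC(=O)C2)O1 | intermediate
22 | (6R)-3,4-dibromo-6-[(3R)-5-oxooxolan-3-yl]oxan-2-one (trans-dibromide, diastereomers) | O=C1C(Br)C(Br)C[C@H]([C@H]2COC(=O)C2)O1 | intermediate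
23 | (6R)-3-bromo-6-[(3R)-5-oxooxolan-3-yl]-5,6-dihydro-2H-pyran-2-one | O=C1C(Br)=CC[C@H]([C@H]2COC(=O)C2)O1 | intermediate
24 | 9-[(3E)-4-methyl-6-(2,6,6-trimethylcyclohex-1-en-1-yl)hex-3-en-1-yl]-9-borabicyclo[3.3.1]nonane | CC1=C(CC/C(C)=C/CCB2C3CCCC2CCC3)C(C)(C)CCC1 | intermediate
25 | (6R)-3-[(3E)-4-methyl-6-(2,6,6-trimethylcyclohex-1-en-1-yl)hex-3-en-1-yl]-6-[(3R)-5-oxooxolan-3-yl]-5,6-dihydro-2H-pyran-2-one | CC1=C(CC/C(C)=C/CCC2=CC[C@H]([C@H]3COC(=O)C3)OC2=O)C(C)(C)CCC1 | target

Total step count: 12. Longest linear sequence: 7 steps (steps 1–6 and 12); the lactone fragment takes 5 steps (7–11).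

Steps most likely to fail

Step 1. The cis-methyl group disfavours the s-cis conformer of the diene, so the cycloaddition may be outrun by acid-induced oligomerisation of the diene or by [2+2] and ene pathways from the s-trans conformer. The fallback keeps the two-bond ring construction but changes it to a Michael addition–aldol condensation. It does not set out from a numbered compound: it starts, in place of 1 and 2, from mesityl oxide (CC(=O)C=C(C)C) and methyl acetoacetate (CC(=O)CC(=O)OC), and comes back to the route at 4. Heating the two with BF3·OEt2 should give methyl 2,6,6-trimethyl-4-oxocyclohex-2-ene-1-carboxylate F1: the acetoacetate α-carbon adds to the β-carbon of mesityl oxide, and the methyl ketone of the mesityl oxide part then condenses onto the acetoacetate carbonyl. NaBH4/CeCl3 in MeOH should reduce the ketone to methyl 4-hydroxy-2,6,6-trimethylcyclohex-2-ene-1-carboxylate F2. TsOH in refluxing toluene should dehydrate it to the conjugated dienoate methyl 2,6,6-trimethylcyclohexa-1,3-diene-1-carboxylate F3. Diimide (TsNHNH2, NaOAc, heat) should then reduce only the cis-disubstituted C3=C4 bond to give 4.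

Step 9. During the slow cycloaddition the β-acyloxy aldehyde may lose the lactone carboxylate by β-elimination or epimerise at its α-carbon, and the neighbouring stereocentre may erode catalyst control of the facial selectivity. The fallback sets out from 17 and comes back at 21, replacing the cycloaddition by allylation and ring-closing metathesis. Brown allylation with the enantiomer of B-allyldiisopinocampheylborane that adds to the Re face (Et2O, −78 °C, buffered peroxide work-up) should consume the aldehyde within minutes and give (4R)-4-[(1R)-1-hydroxybut-3-en-1-yl]oxolan-2-one F4. Immediate acylation with acryloyl chloride and iPr2NEt (CH2Cl2, −78 to 0 °C, to forestall acyl migration between the two hydroxyl groups) should give (1R)-1-[(3R)-5-oxooxolan-3-yl]but-3-en-1-yl prop-2-enoate F5. Ring-closing metathesis with the second-generation Grubbs catalyst RuCl2(=CHPh)(PCy3)(H2IMes) in refluxing CH2Cl2 should close the dihydropyranone 21.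

Step 12. The aqueous base needed for transmetallation may open the lactones (hydrolysis or vinylogous elimination at the dihydropyranone), and the alkylborane may undergo protodeboronation or β-hydride elimination instead of coupling. The fallback sets out from 12 and comes back at 25 through a base-free organozinc coupling. Hydroboration of 12 with 9-BBN-H as before but with oxidative work-up (H2O2, NaOH) should give (3E)-4-methyl-6-(2,6,6-trimethylcyclohex-1-en-1-yl)hex-3-en-1-ol F6. I2, PPh3 and imidazole should give 2-[(3E)-6-iodo-3-methylhex-3-en-1-yl]-1,3,3-trimethylcyclohex-1-ene F7. Zinc dust with LiCl in THF should insert to give the alkylzinc iodide [(3E)-4-methyl-6-(2,6,6-trimethylcyclohex-1-en-1-yl)hex-3-en-1-yl]zinc iodide F8. Negishi coupling of F8 with 23 (Pd(OAc)2, SPhos, THF, rt) should give 25.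

Further compounds
F1 | step 1 | methyl 2,6,6-trimethyl-4-oxocyclohex-2-ene-1-carboxylate (racemic) | COC(=O)C1C(C)=CC(=O)CC1(C)C
F2 | step 1 | methyl 4-hydroxy-2,6,6-trimethylcyclohex-2-ene-1-carboxylate (racemic, diastereomers) | COC(=O)C1C(C)=CC(O)CC1(C)C
F3 | step 1 | methyl 2,6,6-trimethylcyclohexa-1,3-diene-1-carboxylate | COC(=O)C1=C(C)C=CCC1(C)C
F4 | step 9 | (4R)-4-[(1R)-1-hydroxybut-3-en-1-yl]oxolan-2-one | C=CC[C@H]([C@H]1COC(=O)C1)O
F5 | step 9 | (1R)-1-[(3R)-5-oxooxolan-3-yl]but-3-en-1-yl prop-2-enoate | C=CC[C@H]([C@H]1COC(=O)C1)OC(=O)C=C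
F6 | step 12 | (3E)-4-methyl-6-(2,6,6-trimethylcyclohex-1-en-1-yl)hex-3-en-1-ol | CC1=C(CC/C(C)=C/CCO)C(C)(C)CCC1
F7 | step 12 | 2-[(3E)-6-iodo-3-methylhex-3-en-1-yl]-1,3,3-trimethylcyclohex-1-ene | CC1=C(CC/C(C)=C/CCI)C(C)(C)CCC1
F8 | step 12 | [(3E)-4-methyl-6-(2,6,6-trimethylcyclohex-1-en-1-yl)hex-3-en-1-yl]zinc iodide | CC1=C(CC/C(C)=C/CC[Zn]I)C(C)(C)CCC1
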